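A closed, stirred vessel at constant temperature is charged with solid substrate, which dissolves, and with reagent. Dissolved substrate and reagent give target, and dissolved substrate can also attack target to give side product.

| setting | noon | winter | flask |
|---|---|---|---|
| solid substrate | 0.10 M | 0.10 M | 0.10 M |
| reagent | 0.048 M | 0.071 M | 0.0950 M |
| remark | run made earlier | run made earlier |  |
| time |  |  | 6.0 min |

| run | time / min | target / % |
|---|---|---|
| noon | 0.667 | 7.1 |
| noon | 1.33 | 5.0 |
| noon | 2.00 | 4.5 |
| noon | 2.50 | 2.9 |
| noon | 3.00 | 2.8 |
| noon | 4.00 | 1.8 |
| winter | 0.250 | 6.9 |
| winter | 0.667 | 11.0 |
| winter | 1.33 | 9.9 |
| winter | 2.00 | 8.7 |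
| winter | 3.00 | 8.1 |
| winter | 4.00 | 8.6 |

(readings scatter by 0.5 percentage points)

- in percentages every species weighs as the solid substrate in it: one side product counts as two
- as a solid, counted per litre of solution: solid substrate
- steps thought possible: dissolved substrate + reagent -> target; solid substrate <-> dissolved substrate; dissolved substrate + target -> side product; reagent -> decomposition product; target <-> isomer of the product
- at the start none of the solid substrate is in solution

1. target at 6.0 min, in percent of the solid substrate charged
2. the change that raises the amount of target at 6.0 min, in percent of the solid substrate charged most ("none" if none brings more than 2 percentage points) (cedar / elm / maple / none)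
3. amount of target at 6.0 min, in percent of the solid substrate charged, after elm

- cedar: doubling the dissolution coefficient of the solid substrate, all else as stated
- elm: doubling the solubility of the solid substrate, all else as stated
- maple: doubling the amount of reagent, all else as stated

Substrate that ends in target has taken one reagent, while side product holds two substrates on one reagent. So a charge that ends wholly in side product takes reagent equal to half the charged substrate. Charged reagent minus half the charged substrate is 0.0450 M in the flask: the spare reagent. Where it is below zero, reagent is the limiting reagent on either route. The noon run has −0.00200 M, and its target falls to a reading of 1.8 % at 4.00 min. The winter run has 0.0210 M, and its target levels off, with readings of 8.1 % and 8.6 %. The last two winter readings give 0.398 of target per unit of spare reagent; taking that ratio as holding in the flask, this reckoning puts the flask at 17.9 %.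

Now the settings. Cedar speeds the dissolving, but the winter peak is read at 0.667 min, earlier than 6.0 min, and spare reagent stays as it is. Elm raises c(dissolved substrate), yet the two reaction steps that consume it both carry it as a factor, so at given c(reagent) and c(target) their ratio does not depend on it, and the reckoning remains at 17.9 %. Maple lifts spare reagent to 0.140 M, so this reckoning chooses maple.

The forecast says 17 % (13 % to 21 %), 18 % after elm, and maple, holding that “Faster dissolution or higher solubility changes only the speed, not the partition”. Its figure for the flask as charged is lower than this reckoning's, and its choice is the same.

The flask gives 13.3 %, and 13.3 % after elm. The changes in target are −0.018 percentage points for cedar, −0.054 points for elm and 12 points for maple.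

    dissolved substrate + reagent → target (k = 0.400 L mol⁻¹ s⁻¹)
    solid substrate ⇌ dissolved substrate, rate k2*(cs2 - [dissolved substrate]) while solid is left; crystals form when [dissolved substrate] > cs2 (solubility = 0.0620 M, k = 0.150 s⁻¹)
    dissolved substrate + target → side product (k = 1.20 L mol⁻¹ s⁻¹)
    reagent → decomposition product (k = 1.10 × 10⁻⁵ s⁻¹)
    target ⇌ isomer of the product (K = 0.970, k = 0.340 s⁻¹)

Target passes forward into isomer of the product with a half-life of 2.0 s, far shorter than 6.0 min. The flask at 6.00 min holds 13.3 % target beside 12.9 % isomer. Spare reagent less half of those two is 0.0319 M, and the reagent found is 0.0317 M. With 0.40 M of solid substrate, spare reagent is −0.105 M, and that neighbouring flask keeps 0.026 % of its reagent and 0.00626 % target.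

The runs come from a simulation on assumed constants.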